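**Retrosynthetic overview**
- The target is traced back, through ketone-to-CH2 reduction, cleavage of four benzyl ethers and saturation of two C≡C bonds, to a diaryl ketone that carries two diarylalkyne arms.
- Key disconnection: the four C(sp2)–C(sp) bonds of that ketone. Each CH2–CH2 tether of the target joins C3 of a central phenol ring A (ortho to the bridging CH2 on C4, meta to both ring oxygens) to C1' of a guaiacyl ring B, so both tether carbons come from one acetylene unit set between a core di-iodide and a guaiacyl iodide.
- The ring-A carbon that bears the tether is meta to both oxygens and cannot be reached by electrophilic substitution, so its halogen is bought with the arene (5-bromoresorcinol dibenzyl ether). The core ketone is assembled from two ortho-bromoaryl Grignard units and ethyl formate, the carbonyl then differentiates the ortho-oxygen (to OMe) from the para-oxygen (OBn), and Br is exchanged for I.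
- No ring is formed: the four benzene rings are bought and only linked (central C–C bonds in step 2, tether bonds in step 8).

Key step: step 8

Remark: the target has no stereocentre, axis or double-bond geometry, so it is one achiral compound and no stereocontrol is needed.
Remark: 1,3-bis(benzyloxy)-5-bromobenzene is taken as a catalogue compound.

**Step 1**
Reactants: 1 1,3-bis(benzyloxy)-5-bromobenzene
Product: 2 1,5-bis(benzyloxy)-3-bromo-2-iodobenzene
Conditions: NIS (1.0 equiv), TFA (cat.), MeCN, 0 °C → rt, dark
Reagents that add atoms: N-iodosuccinimide, O=C1CCC(=O)N1I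
Why: Electrophilic aromatic iodination; the site next to bromine is para to one ether and ortho to the other and is less hindered than the site between the two benzyloxy groups, so iodine should enter there.

**Step 2**
Reactants: 2 1,5-bis(benzyloxy)-3-bromo-2-iodobenzene (2 equiv); 3 ethyl formate
Product: 6 bis[2,4-bis(benzyloxy)-6-bromophenyl]methanol, via [2,4-bis(benzyloxy)-6-bromophenyl]magnesium chloride 4 (not isolated), via 2,4-bis(benzyloxy)-6-bromobenzaldehyde 5 (not isolated)
Conditions: i-PrMgCl·LiCl (1.05 equiv), THF, −40 °C; then HCO2Et (0.48 equiv), −40 → 0 °C; aq NH4Cl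
Reagents that add atoms: none
Why: Iodine–magnesium exchange with the turbo-Grignard reagent takes C–I in preference to C–Br and gives an ortho-bromoaryl Grignard that is stable below 0 °C; double Grignard addition to ethyl formate through aldehyde 5 should give the symmetrical carbinol, as in the standard preparation of bis(2-bromophenyl)methanol.

**Step 3**
Reactants: 6 bis[2,4-bis(benzyloxy)-6-bromophenyl]methanol
Product: 7 bis[2,4-bis(benzyloxy)-6-bromophenyl]methanone
Conditions: Dess–Martin periodinane, NaHCO3, CH2Cl2, rt
Reagents that add atoms: none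
Why: Dess–Martin oxidation of a secondary diaryl carbinol; the bicarbonate buffer keeps the electron-rich benzhydrol from ionising.

**Step 4**
Reactants: 7 bis[2,4-bis(benzyloxy)-6-bromophenyl]methanone
Product: 8 bis[4-(benzyloxy)-2-bromo-6-hydroxyphenyl]methanone
Conditions: MgBr2·OEt2 (5 equiv), toluene–Et2O, 80 °C; 1 M HCl work-up
Reagents that add atoms: none
Why: Chelation-controlled ether cleavage: magnesium bridges the carbonyl oxygen and the ortho ether oxygen and bromide attacks that benzylic carbon, while the para ethers cannot chelate and should stay intact.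

**Step 5**
Reactants: 8 bis[4-(benzyloxy)-2-bromo-6-hydroxyphenyl]methanone
Product: 9 bis[4-(benzyloxy)-2-bromo-6-methoxyphenyl]methanone
Conditions: MeI, K2CO3, DMF, 40 °C
Reagents that add atoms: iodomethane, CI
Why: Williamson O-methylation of the two carbonyl-chelated phenols; at 40 °C alkylation should outrun any displacement of the ortho' bromide by phenoxide.

**Step 6**
Reactants: 9 bis[4-(benzyloxy)-2-bromo-6-methoxyphenyl]methanone
Product: 10 bis[4-(benzyloxy)-2-iodo-6-methoxyphenyl]methanone
Conditions: CuI (10 mol %), trans-N,N'-dimethylcyclohexane-1,2-diamine (20 mol %), NaI (4 equiv), 1,4-dioxane, 110 °C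
Reagents that add atoms: sodium iodide, [Na+].[I-]
Why: Copper-catalysed aromatic Finkelstein halogen exchange, driven by precipitation of NaBr from dioxane; each bromide has only the carbonyl as ortho neighbour and the ethers and ketone are inert.

**Step 7**
Reactants: 11 4-iodo-2-methoxyphenol
Product: 12 1-(benzyloxy)-4-iodo-2-methoxybenzene
Conditions: BnBr, K2CO3, DMF, rt
Reagents that add atoms: benzyl bromide, BrCc1ccccc1
Why: Williamson O-benzylation of a phenol; the aryl iodide is untouched.

**Step 8**
Reactants: 10 bis[4-(benzyloxy)-2-iodo-6-methoxyphenyl]methanone; 13 ethynyltrimethylsilane (2.5 equiv); 12 1-(benzyloxy)-4-iodo-2-methoxybenzene (2.3 equiv)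
Product: 16 bis{4-(benzyloxy)-2-[(4-(benzyloxy)-3-methoxyphenyl)ethynyl]-6-methoxyphenyl}methanone, via bis{4-(benzyloxy)-2-methoxy-6-[(trimethylsilyl)ethynyl]phenyl}methanone 14 (not isolated), via bis[4-(benzyloxy)-2-ethynyl-6-methoxyphenyl]methanone 15 (not isolated)
Conditions: PdCl2(PPh3)2 (6 mol %), CuI (10 mol %), Et3N, degassed toluene, rt; excess 13 stripped in vacuo; then 12, DBU (excess), H2O (1 equiv), toluene, rt → 50 °C
Reagents that add atoms: none
Why: Pd(0) inserts into each C–I bond of 10, the copper acetylide of 13 transmetalates and reductive elimination gives bis(silylalkyne) 14; DBU with one equivalent of water then cleaves both C–Si bonds, and each terminus of 15, released slowly, enters a second Pd/Cu cycle with iodide 12 to give 16. The closest known reaction type is the one-pot Sonogashira coupling, in situ desilylation and second Sonogashira coupling that gives unsymmetrical diarylalkynes from ethynyltrimethylsilane. No ring is closed and no stereocentre is formed. The selectivity needed is that every alkyne terminus meets a different aryl iodide: the silyl group blocks the second terminus until the C–I bonds of 10 are consumed, and the volatile excess of 13 is removed before 12 is added so that 12 is not diverted to the symmetrical bis(guaiacyl)acetylene. The iodides of 10 are ortho to the carbonyl and meta to both alkoxy groups, so oxidative addition is not slowed by the donors, and slow unmasking keeps the free terminal alkyne low, which should suppress Glaser coupling. Cyclisation of the ortho-alkynyl ketone onto the carbonyl is disfavoured because the tetra-ortho-substituted, electron-rich diaryl ketone is a poor electrophile and the medium is basic, free of Lewis acids and kept at or below 50 °C.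

**Step 9**
Reactants: 16 bis{4-(benzyloxy)-2-[(4-(benzyloxy)-3-methoxyphenyl)ethynyl]-6-methoxyphenyl}methanone
Product: 17 bis{4-hydroxy-2-[2-(4-hydroxy-3-methoxyphenyl)ethyl]-6-methoxyphenyl}methanone
Conditions: H2 (1 atm), 10 % Pd/C, EtOAc–MeOH, rt
Reagents that add atoms: none
Why: Heterogeneous hydrogenation saturates both diarylalkynes and hydrogenolyses the four benzyl ethers; the twisted, hindered diaryl ketone is expected to survive neutral conditions, and any partial reduction of it converges in step 10.

**Step 10**
Reactants: 17 bis{4-hydroxy-2-[2-(4-hydroxy-3-methoxyphenyl)ethyl]-6-methoxyphenyl}methanone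
Product: 18 4,4'-methylenebis{3-[2-(4-hydroxy-3-methoxyphenyl)ethyl]-5-methoxyphenol} (CNP0079383.0)
Conditions: Et3SiH (6 equiv), TFA, CH2Cl2, 0 °C → rt
Reagents that add atoms: none
Why: Ionic hydrogenation of a diaryl ketone: protonation, hydride transfer from the silane, ionisation of the benzhydrol and a second hydride transfer; the cation is stabilised by a para-hydroxyl and an ortho-methoxyl on each ring, and excess silane should capture it before it reacts elsewhere.

**Compound list**
1 | 1,3-bis(benzyloxy)-5-bromobenzene | Brc1cc(OCc2ccccc2)cc(OCc2ccccc2)c1 | starting material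
2 | 1,5-bis(benzyloxy)-3-bromo-2-iodobenzene | Ic1c(Br)cc(OCc2ccccc2)cc1OCc1ccccc1 | intermediate
3 | ethyl formate | CCOC=O | starting material
4 | [2,4-bis(benzyloxy)-6-bromophenyl]magnesium chloride | Cl[Mg]c1c(Br)cc(OCc2ccccc2)cc1OCc1ccccc1 | intermediate
5 | 2,4-bis(benzyloxy)-6-bromobenzaldehyde | O=Cc1c(Br)cc(OCc2ccccc2)cc1OCc1ccccc1 | intermediate
6 | bis[2,4-bis(benzyloxy)-6-bromophenyl]methanol | OC(c1c(Br)cc(OCc2ccccc2)cc1OCc1ccccc1)c1c(Br)cc(OCc2ccccc2)cc1OCc1ccccc1 | intermediate
7 | bis[2,4-bis(benzyloxy)-6-bromophenyl]methanone | O=C(c1c(Br)cc(OCc2ccccc2)cc1OCc1ccccc1)c1c(Br)cc(OCc2ccccc2)cc1OCc1ccccc1 | intermediate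
8 | bis[4-(benzyloxy)-2-bromo-6-hydroxyphenyl]methanone | O=C(c1c(Br)cc(OCc2ccccc2)cc1O)c1c(Br)cc(OCc2ccccc2)cc1O | intermediate
9 | bis[4-(benzyloxy)-2-bromo-6-methoxyphenyl]methanone | O=C(c1c(Br)cc(OCc2ccccc2)cc1OC)c1c(Br)cc(OCc2ccccc2)cc1OC | intermediate
10 | bis[4-(benzyloxy)-2-iodo-6-methoxyphenyl]methanone | O=C(c1c(I)cc(OCc2ccccc2)cc1OC)c1c(I)cc(OCc2ccccc2)cc1OC | intermediate
11 | 4-iodo-2-methoxyphenol | COc1cc(I)ccc1O | starting material
12 | 1-(benzyloxy)-4-iodo-2-methoxybenzene | COc1cc(I)ccc1OCc1ccccc1 | intermediate
13 | ethynyltrimethylsilane | C#C[Si](C)(C)C | starting material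
14 | bis{4-(benzyloxy)-2-methoxy-6-[(trimethylsilyl)ethynyl]phenyl}methanone | O=C(c1c(C#C[Si](C)(C)C)cc(OCc2ccccc2)cc1OC)c1c(C#C[Si](C)(C)C)cc(OCc2ccccc2)cc1OC | intermediate
15 | bis[4-(benzyloxy)-2-ethynyl-6-methoxyphenyl]methanone | O=C(c1c(C#C)cc(OCc2ccccc2)cc1OC)c1c(C#C)cc(OCc2ccccc2)cc1OC | intermediate
16 | bis{4-(benzyloxy)-2-[(4-(benzyloxy)-3-methoxyphenyl)ethynyl]-6-methoxyphenyl}methanone | O=C(c1c(C#Cc2ccc(OCc3ccccc3)c(OC)c2)cc(OCc2ccccc2)cc1OC)c1c(C#Cc2ccc(OCc3ccccc3)c(OC)c2)cc(OCc2ccccc2)cc1OC | intermediate
17 | bis{4-hydroxy-2-[2-(4-hydroxy-3-methoxyphenyl)ethyl]-6-methoxyphenyl}methanone | O=C(c1c(CCc2ccc(O)c(OC)c2)cc(O)cc1OC)c1c(CCc2ccc(O)c(OC)c2)cc(O)cc1OC | intermediate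
18 | 4,4'-methylenebis{3-[2-(4-hydroxy-3-methoxyphenyl)ethyl]-5-methoxyphenol} | COc1cc(CCc2cc(O)cc(OC)c2Cc2c(CCc3ccc(O)c(OC)c3)cc(O)cc2OC)ccc1O | target

**Step count**
Total: 10 steps. Longest linear sequence: 9 steps (steps 1–6 and 8–10, from 1 to 18); step 7 is a one-step side branch.

**Steps most likely to fail**

Step 8. The four-fold coupling may stop at partly coupled material, the unmasked diyne may homocouple oxidatively, residual silylacetylene may consume the guaiacyl iodide, or the ortho-alkynyl ketone may cyclise onto the carbonyl. The fallback sets out from 12 and returns at 16, putting the alkyne on the guaiacyl side first. 12 is coupled with 13 (PdCl2(PPh3)2, CuI, Et3N, THF, rt) to give [(4-benzyloxy-3-methoxyphenyl)ethynyl]trimethylsilane F1. K2CO3 in MeOH removes silicon to give 1-(benzyloxy)-4-ethynyl-2-methoxybenzene F2, a stable arylacetylene that can be isolated. F2 (2.4 equiv) is then coupled twice with 10 (PdCl2(PPh3)2, CuI, Et3N, THF, rt → 40 °C) to give 16. The sensitive ortho-ethynyl ketone 15 is never generated in this order.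

Step 10. The diarylmethyl cation may be intercepted by a tethered guaiacyl ring in a seven-membered Friedel–Crafts closure, or reduction may stall because hydride delivery to the tetra-ortho-substituted centre is slow. The fallback sets out from 10 and returns at 18, removing the carbonyl oxygen before the tethers exist. 10 is reduced with Et3SiH and BF3·OEt2 (CH2Cl2–MeCN, 0 °C → rt) to bis[4-(benzyloxy)-2-iodo-6-methoxyphenyl]methane F3. F3 is taken through the same one-pot sequence as step 8 with 13 and then 12, via bis{4-(benzyloxy)-2-methoxy-6-[(trimethylsilyl)ethynyl]phenyl}methane F4 and bis[4-(benzyloxy)-2-ethynyl-6-methoxyphenyl]methane F5, to bis{4-(benzyloxy)-2-[(4-(benzyloxy)-3-methoxyphenyl)ethynyl]-6-methoxyphenyl}methane F6. Hydrogenation of F6 (H2, Pd/C, EtOAc–MeOH) saturates the alkynes and cleaves the benzyl ethers to give 18 directly.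

Step 4. The chelate that distinguishes the ortho ethers is weakened by the twist of the tetra-ortho-substituted ketone, so cleavage may be slow or spread to the para ethers. The fallback sets out from 7 and returns at 8, reversing the sense of the differentiation. All four benzyl ethers are removed with BCl3 and pentamethylbenzene (CH2Cl2, −78 °C) to give bis(2-bromo-4,6-dihydroxyphenyl)methanone F7. BnBr (2.1 equiv) with KHCO3 in DMF at 40 °C then alkylates only the more acidic, non-chelated para-hydroxyls to give 8.

**Further compounds**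
F1 | step 8 | [(4-benzyloxy-3-methoxyphenyl)ethynyl]trimethylsilane | COc1cc(C#C[Si](C)(C)C)ccc1OCc1ccccc1
F2 | step 8 | 1-(benzyloxy)-4-ethynyl-2-methoxybenzene | COc1cc(C#C)ccc1OCc1ccccc1
F3 | step 10 | bis[4-(benzyloxy)-2-iodo-6-methoxyphenyl]methane | COc1cc(OCc2ccccc2)cc(I)c1Cc1c(I)cc(OCc2ccccc2)cc1OC
F4 | step 10 | bis{4-(benzyloxy)-2-methoxy-6-[(trimethylsilyl)ethynyl]phenyl}methane | COc1cc(OCc2ccccc2)cc(C#C[Si](C)(C)C)c1Cc1c(C#C[Si](C)(C)C)cc(OCc2ccccc2)cc1OC
F5 | step 10 | bis[4-(benzyloxy)-2-ethynyl-6-methoxyphenyl]methane | COc1cc(OCc2ccccc2)cc(C#C)c1Cc1c(C#C)cc(OCc2ccccc2)cc1OC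
F6 | step 10 | bis{4-(benzyloxy)-2-[(4-(benzyloxy)-3-methoxyphenyl)ethynyl]-6-methoxyphenyl}methane | COc1cc(OCc2ccccc2)cc(C#Cc2ccc(OCc3ccccc3)c(OC)c2)c1Cc1c(C#Cc2ccc(OCc3ccccc3)c(OC)c2)cc(OCc2ccccc2)cc1OC
F7 | step 4 | bis(2-bromo-4,6-dihydroxyphenyl)methanone | O=C(c1c(Br)cc(O)cc1O)c1c(Br)cc(O)cc1O
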